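The readings were generated by integration with constants of no real substance, and the scatter is random.

If I am to repeat this coupling, I must decide two things before charging the flask: how much coupling partner to use, and whether 40 h is long enough for product to take the lead.

| flask | starting material | coupling partner | precatalyst | remark | time |
|---|---|---|---|---|---|
| larch | 0.050 M | 0.22 M | 5 mM | run made earlier |  |
| ash | 0.050 M | 0.69 M | 5 mM | run made earlier |  |
| dawn | 0.050 M | 0.450 M | 5.0 mM |  | 40 h |
| spring | 0.050 M | 0.200 M | 5.0 mM |  | 40 h |
| autumn | 0.050 M | 0.300 M | 5.0 mM |  | 40 h |

| run | time / h | catalyst intermediate A / % | product / % | catalyst intermediate C / % | starting material / % |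
|---|---|---|---|---|---|
| larch | 6.00 | 0.7 | 1.4 | 0.1 | 96.7 |
| larch | 12.0 | 1.6 | 7.5 | 0 | 90.7 |
| larch | 15.0 | 1.7 | 11.4 | 0.2 | 87.2 |
| larch | 25.0 | 0.8 | 23.3 | 0 | 76.1 |
| larch | 30.0 | 0.6 | 28.4 | 0 | 69.2 |
| larch | 40.0 | 1.3 | 39.2 | 0.4 | 59.7 |
| ash | 6.00 | 0.9 | 2.3 | 0 | 97.1 |
| ash | 12.0 | 0.2 | 8.2 | 0.4 | 91.1 |
| ash | 15.0 | 1.1 | 12.0 | 0.2 | 86.9 |
| ash | 25.0 | 0.2 | 22.7 | 0 | 75.8 |
| ash | 30.0 | 0.5 | 29.4 | 0 | 69.7 |
| ash | 40.0 | 0.7 | 39.2 | 0.8 | 59.5 |

(scatter of a reading: 0.5 percentage points)

- percentages count the starting material that a species holds: one resting dimer counts as two
- the numbers in the tables scatter with a standard deviation of 0.5 percentage points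
- what may be going on: precatalyst <-> free catalyst; catalyst intermediate A -> catalyst intermediate B; starting material + free catalyst <-> catalyst intermediate A; 2 catalyst intermediate B <-> resting dimer; coupling partner + catalyst intermediate B <-> catalyst intermediate C; catalyst intermediate C -> free catalyst + product

- which of these there is most of at the end, counted by the starting material in it, dawn (catalyst intermediate A / product / starting material / catalyst intermediate C)
- which of these there is most of at the end, counted by the starting material in it, spring (catalyst intermediate A / product / starting material / catalyst intermediate C)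
- which of these there is most of at the end, counted by the starting material in it, autumn (catalyst intermediate A / product / starting material / catalyst intermediate C)
- final amount of the leader among these, as a percentage of the starting material charged, in dawn
- final amount of the leader among these, as a percentage of the starting material charged, in spring
- final amount of the leader among these, as a percentage of the starting material charged, in autumn

I take the partner first. From larch to ash the coupling partner grows by a factor of 3.14, yet starting material at 40.0 h reads 59.7 % and 59.5 %, which lie within the scatter of 0.5 percentage points. So I lean towards spring's 0.200 M, although it stands a little below larch's charge. Starting material, at 0.050 M, stays the limiting reagent there.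

For the time I go to logarithms and work in powers of ten. I leave out the early readings, because larch gains 1.4 % of product by 6.00 h but 6.1 points in the following stretch to 12.0 h, so the reaction starts slowly. From 15.0 h to 40.0 h, larch falls by 0.165 of a power of ten, which gives 152 h. I call this the decade time: the hours starting material needs to fall tenfold if it falls in a pseudo-first-order way. It is a reading and carries the scatter, but ash gives 152 h over the same stretch.

In larch at 40.0 h, starting material and product hold nearly all of the charge, so the lead changes close to where starting material reaches half. That is a further 0.0770 of a power of ten, which puts the crossing near 51.7 h, later than 40 h. I therefore expect starting material to lead in dawn, spring and autumn, near larch's 59.7 %. I decide to charge the smaller amount of partner and to watch the clock.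

The forecast also names starting material for dawn, spring and autumn, with 59.6 % in dawn, 60 % in spring and 59.8 % in autumn, holding the rate to be “zero order in partner across this range”.

Starting material leads in dawn, spring and autumn, with 59.9 % in dawn, 60.1 % in spring and 60.0 % in autumn.

    precatalyst ⇌ free catalyst (K = 0.210, k = 1.20 × 10⁻⁵ s⁻¹)
    catalyst intermediate A → catalyst intermediate B (k = 3.20 × 10⁻⁴ s⁻¹)
    starting material + free catalyst ⇌ catalyst intermediate A (K = 60.0 M⁻¹, k = 0.00760 M⁻¹ s⁻¹)
    2 catalyst intermediate B ⇌ resting dimer (K = 14000 M⁻¹, k = 0.00590 M⁻¹ s⁻¹)
    coupling partner + catalyst intermediate B ⇌ catalyst intermediate C (K = 14.0 M⁻¹, k = 0.110 M⁻¹ s⁻¹)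
    catalyst intermediate C → free catalyst + product (k = 0.00220 s⁻¹)

I now use the decade time on autumn left until 6.0 d, with the amounts and the temperature held. Beyond autumn's 60.0 % at 40.0 h, the extra 104 h are 0.684 of a power of ten, so I reckon 12.4 % of starting material. That flask holds 10.9 % of starting material, and product leads with 88.9 %.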